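The earlier runs and the new flask come from a simulation for an exercise, noise included.

Start from a one-step world: each reagent turns substrate into first product, and north-west ends with no bis adduct at all. That is the bound from below. For the bound from above, send every reagent to a second addition: bis adduct costs two reagent, so 1.00 equiv reaches half of the substrate.

in all of them: substrate 0.061 M

| flask | reagent | remark | time |
|---|---|---|---|
| autumn | 0.48 equiv | run made earlier |  |
| summer | 2.1 equiv | run made earlier |  |
| south-west | 0.800 equiv |  | 25 min |
| north-west | 1.00 equiv |  | 25 min |
| west | 2.50 equiv |  | 25 min |

- autumn (time / min: bis adduct / %, triple product / %): 1.33: 0, 0; 2.50: 4, 0; 5.00: 4, 2; 10.0: 3, 0; 20.0: 3, 1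
- summer (time / min: bis adduct / %, triple product / %): 4.00: 34, 0; 8.00: 42, 5; 10.0: 46, 5; 15.0: 45, 8; 20.0: 46, 6

(each reading ± 1.5 percentage points)



1. which of these holds the largest part of the substrate at the end of south-west (bis adduct / substrate / first product / triple product)
2. which of these holds the largest part of the substrate at the end of north-west (bis adduct / substrate / first product / triple product)
3. which of these holds the largest part of the substrate at the end of west (bis adduct / substrate / first product / triple product)
4. amount of bis adduct at the end of north-west, in percent of the substrate charged

Read the stop first. Summer reads level from 10.0 min within the scatter, and autumn's readings at 10.0 min and 20.0 min read alike, so take reagent as the limiting reagent and count equivalents, not minutes, at 25 min.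

Now tighten the bracket with autumn. First product grows with reagent spent, and its second addition grows with reagent spent again, so take bis adduct to go as the square of the equivalents. Average those last two autumn readings, leaving out the earlier ones, which may stand before the stop, and allow two standard errors of that mean either way:

mean bis adduct = 3.00%

bis adduct over squared equivalents = 0.130

Call this the square number, the bis share at the stop over the squared equivalents spent. Multiply by the squared 1.00 equiv:

north-west = 13.0%, bracket 3.81% to 22.2%

The forecast names first product, first product and bis adduct as the largest for south-west, north-west and west. It gives 13% (9% to 19%) for north-west, on the ground that “the second addition is roughly 0.2–0.4 times as fast as the first”. That value stands inside the bracket, level with the 13.0% of the square number.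

The flasks give first product, first product and bis adduct, and north-west holds 19.6% bis adduct.

    substrate + reagent → first product + released group (k = 0.127 M⁻¹ s⁻¹)
    reagent + first product → bis adduct + released group (k = 0.0552 M⁻¹ s⁻¹)
    reagent + bis adduct → triple product + released group (k = 0.0281 M⁻¹ s⁻¹)
    reagent + triple product → over-reaction product (k = 0.183 M⁻¹ s⁻¹)

In north-west the second step has 0.43 of the constant of the first, and at 1.31 min first product is made 4.31 times as fast as it is used up. With 0.10% of the reagent left at 25.0 min, north-west stands at 52.6% first product against 19.6% bis adduct. Its own square number is 0.196, larger than autumn's 0.130. Carried to the neighbour with 0.600 equiv, it gives 7.06%, and that neighbour holds 7.63%.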